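**Retrosynthetic overview**
1. Target ⇒ 3β-acyloxy-4α-acetoxy-eudesm-7(11)-ene: the C8 carbonyl is made last by an anodic allylic C–H oxidation (key C8–O bond, electrochemical).
2. 7(11)-Ene ⇒ 7α-isopropenyl diester (olefin transposition); the esters come from a 3β,4α-diol, (R)-2-methylbutanoic acid and Ac2O.
3. trans-Diol ⇒ 4α-hydroxy-3-ketone (Rubottom) ⇒ Δ3 silyl enol ether (reductive silylation) ⇒ ent-10-epi-α-cyperone.
4. Octalone ⇒ Robinson annulation of (5S)-dihydrocarvone with ethyl vinyl ketone. Ring B is bought with (S)-carvone; ring A is formed in the annulation.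
5. The carvone stereocenter (C7) sets C10, C10 then controls C5, C4 and C3, and C7 is finally erased.

Assumption: (R)-2-methylbutanoic acid is bought as the single enantiomer. Eudesmane numbering is used for the decalin (C10 methyl = β; C11–C13 on C7; C15 on C4). "7-epi" means the C7 substituent is α.

**Step 1**
Reactants: 1 (S)-(+)-carvone
Product: 2 (2S,5S)-dihydrocarvone
Conditions: Zn dust, KOH, EtOH/H2O, reflux
Reagents that add atoms: none
Why: Dissolving-metal conjugate reduction of the enone leaves the isolated isopropenyl group and the bought C5 stereocenter untouched, and the C2 epimer ratio is irrelevant because C2 is enolized in step 2.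

**Step 2**
Reactants: 2 (2S,5S)-dihydrocarvone; 3 ethyl vinyl ketone
Product: 6 ent-10-epi-α-cyperone [(4aS,7S)-octalone; 10β-Me; 7α-isopropenyl], via Michael adduct 4 (not isolated), via bicyclic ketol 5 (not isolated)
Conditions: KOH (0.2 equiv), EtOH, −10 → 20 °C; then 2 M KOH, EtOH, reflux
Reagents that add atoms: none
Why: Robinson annulation (Michael addition, aldol, dehydration) in which the thermodynamic enolate is attacked axially on the half-chair that keeps the isopropenyl group equatorial, so the new chain enters cis and the angular methyl ends trans to the isopropenyl group, which fixes C10 (the minor C10 epimer is removed by chromatography).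

**Step 3**
Reactants: 6 ent-10-epi-α-cyperone
Product: 8 3-(trimethylsilyloxy)-7-epi-eudesma-3,11-diene, via lithium enolate 7 (not isolated)
Conditions: Li (2.2 equiv), t-BuOH (1.0 equiv), NH3/THF, −78 → −33 °C; isoprene; evaporate NH3; TMSCl/Et3N, THF, 0 °C
Reagents that add atoms: chlorotrimethylsilane, C[Si](C)(C)Cl
Why: Stork reductive silylation (Birch-type enone reduction) in which axial protonation of the β-carbanion gives the trans ring fusion (5α-H, anti to the C10 methyl) and the regiospecific Δ3 enolate is trapped on oxygen, while the isolated alkene is not reduced.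

**Step 4**
Reactants: 8 3-(trimethylsilyloxy)-7-epi-eudesma-3,11-diene
Product: 11 4α-hydroxy-7-epi-eudesm-11-en-3-one, via siloxy epoxide 9 (not isolated), via siloxy ketone 10 (not isolated)
Conditions: mCPBA (1.05 equiv), NaHCO3, CH2Cl2, −20 °C; then 1 M HCl, THF, 0 °C
Reagents that add atoms: mCPBA, OOC(=O)c1cccc(Cl)c1
Why: Rubottom oxidation in which the electron-rich tetrasubstituted silyl enol ether is epoxidized far faster than the isopropenyl group and from the α face, anti to the axial C10 methyl, so that silyl migration and hydrolysis give the 4α-OH/4β-Me tertiary ketol.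

**Step 5**
Reactants: 11 4α-hydroxy-7-epi-eudesm-11-en-3-one
Product: 12 7-epi-eudesm-11-ene-3β,4α-diol
Conditions: NaBH4, MeOH, −20 °C
Reagents that add atoms: none
Why: Borohydride reduction by axial (α-face) hydride attack, reinforced by delivery from the 4α-hydroxyl, gives the equatorial 3β-alcohol trans to the tertiary alcohol, as in 4,4-disubstituted 3-oxo terpenoids.

**Step 6**
Reactants: 12 7-epi-eudesm-11-ene-3β,4α-diol; 13 (R)-2-methylbutanoic acid
Product: 14 4α-hydroxy-7-epi-eudesm-11-en-3β-yl (R)-2-methylbutanoate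
Conditions: DCC (1.6 equiv), DMAP (0.2 equiv), CH2Cl2, 0 → 23 °C
Reagents that add atoms: none
Why: Steglich esterification acylates only the secondary equatorial 3β-OH because the tertiary 4α-OH is inert to the carbodiimide/DMAP system, and the α-stereocenter of the acid is not epimerized since no ketene path operates.

**Step 7**
Reactants: 14 4α-hydroxy-7-epi-eudesm-11-en-3β-yl (R)-2-methylbutanoate
Product: 15 4α-acetoxy-7-epi-eudesm-11-en-3β-yl (R)-2-methylbutanoate
Conditions: Ac2O (10 equiv), DMAP (1 equiv), Et3N, CH2Cl2, 40 °C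
Reagents that add atoms: acetic anhydride, CC(=O)OC(C)=O
Why: DMAP-catalysed acylation of the tertiary alcohol under non-acidic conditions leaves the isopropenyl group and the secondary ester in place and changes no stereocenter.

**Step 8**
Reactants: 15 4α-acetoxy-7-epi-eudesm-11-en-3β-yl (R)-2-methylbutanoate
Product: 16 4α-acetoxy-eudesm-7(11)-en-3β-yl (R)-2-methylbutanoate
Conditions: achiral Co(salen)Cl [N,N'-bis(3,5-di-tert-butylsalicylidene)ethylenediamine] (3 mol%), PhSiH3 (6 mol%), benzene, 22 °C
Reagents that add atoms: none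
Why: Metal-hydride hydrogen-atom-transfer olefin isomerization in which reversible H• transfer to the terminal CH2 gives the tertiary C11 radical that loses the C7 hydrogen, forming the tetrasubstituted alkene that is inert to further HAT; relief of the axial isopropenyl strain drives the shift and the C7 stereocenter is erased after having done its work.

**Step 9**
Reactants: 16 4α-acetoxy-eudesm-7(11)-en-3β-yl (R)-2-methylbutanoate
Product: 18 4α-acetoxy-8-oxoeudesm-7(11)-en-3β-yl (R)-2-methylbutanoate (target), via allylic peroxide 17 (not isolated)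
Conditions: Cl4NHPI (20 mol%), pyridine (2 equiv), t-BuOOH (1.5 equiv), LiClO4 (0.6 equiv), acetone, RVC(+)/RVC(−), undivided cell, 10 mA/mmol, 23 °C
Reagents that add atoms: tert-butyl hydroperoxide, CC(C)(C)OO
Why: Proposed new method: N-oxyl-mediated anodic allylic C–H oxidation applied to an exocyclic tetrasubstituted isopropylidene with four competing allylic sites, where the bulky electrophilic phthalimide-N-oxyl should abstract the stereoelectronically aligned axial 8β-H because both C6 hydrogens are shielded by the axial C4 and C10 methyls and the peri 4α-acetate and are inductively deactivated, the C8/C11 allyl radical is trapped by t-BuOO• at the less hindered secondary C8, and pyridine-induced Kornblum–DeLaMare-type loss of t-BuOH gives the conjugated enone; the closest known reaction type is the electrochemical allylic oxidation of endocyclic tri- and tetrasubstituted olefins with N-hydroxyphthalimide mediators and t-BuOOH.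

**Compound list**
1 | (S)-(+)-carvone | CC(=C)[C@H]1CC=C(C)C(=O)C1 | starting material
2 | (2S,5S)-dihydrocarvone (C2 epimer also present, inconsequential) | CC(=C)[C@H]1CC[C@H](C)C(=O)C1 | intermediate
3 | ethyl vinyl ketone (pent-1-en-3-one) | CCC(=O)C=C | starting material
4 | (2S,5S)-2-methyl-2-(3-oxopentyl)-5-(prop-1-en-2-yl)cyclohexan-1-one (Michael adduct) | CCC(=O)CC[C@]1(C)CC[C@H](C(C)=C)CC1=O | intermediate
5 | 5-hydroxy-7-epi-eudesm-11-en-3-one (bicyclic ketol; C4/C5 configuration not defined, both dehydrate) | O=C1CC[C@]2(C)CC[C@H](C(C)=C)CC2(O)C1C | intermediate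
6 | ent-10-epi-α-cyperone, (4aS,7S)-1,4a-dimethyl-7-(prop-1-en-2-yl)-4,4a,5,6,7,8-hexahydronaphthalen-2(3H)-one | O=C1CC[C@]2(C)CC[C@H](C(C)=C)CC2=C1C | intermediate
7 | lithium Δ3-enolate of 7-epi-eudesm-11-en-3-one (5α-H) | [Li+].[O-]C1=C(C)[C@@H]2C[C@@H](C(C)=C)CC[C@@]2(C)CC1 | intermediate
8 | 3-(trimethylsilyloxy)-7-epi-eudesma-3,11-diene (5α-H, 10β-Me) | C[Si](C)(C)OC1=C(C)[C@@H]2C[C@@H](C(C)=C)CC[C@@]2(C)CC1 | intermediate
9 | 3α,4α-epoxy-3β-(trimethylsilyloxy)-7-epi-eudesm-11-ene | C[Si](C)(C)O[C@]31CC[C@]2(C)CC[C@H](C(C)=C)C[C@H]2[C@]1(C)O3 | intermediate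
10 | 4α-(trimethylsilyloxy)-7-epi-eudesm-11-en-3-one | O=C1CC[C@]2(C)CC[C@H](C(C)=C)C[C@H]2[C@]1(C)O[Si](C)(C)C | intermediate
11 | 4α-hydroxy-7-epi-eudesm-11-en-3-one (4β-Me, 5α-H) | O=C1CC[C@]2(C)CC[C@H](C(C)=C)C[C@H]2[C@]1(C)O | intermediate
12 | 7-epi-eudesm-11-ene-3β,4α-diol | O[C@H]1CC[C@]2(C)CC[C@H](C(C)=C)C[C@H]2[C@]1(C)O | intermediate
13 | (R)-2-methylbutanoic acid | CC[C@@H](C)C(=O)O | starting material
14 | 4α-hydroxy-7-epi-eudesm-11-en-3β-yl (R)-2-methylbutanoate | CC[C@@H](C)C(=O)O[C@H]1CC[C@]2(C)CC[C@H](C(C)=C)C[C@H]2[C@]1(C)O | intermediate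
15 | 4α-acetoxy-7-epi-eudesm-11-en-3β-yl (R)-2-methylbutanoate | CC[C@@H](C)C(=O)O[C@H]1CC[C@]2(C)CC[C@H](C(C)=C)C[C@H]2[C@]1(C)OC(C)=O | intermediate
16 | 4α-acetoxy-eudesm-7(11)-en-3β-yl (R)-2-methylbutanoate | CC[C@@H](C)C(=O)O[C@H]1CC[C@]2(C)CCC(=C(C)C)C[C@H]2[C@]1(C)OC(C)=O | intermediate
17 | 4α-acetoxy-8-(tert-butylperoxy)eudesm-7(11)-en-3β-yl (R)-2-methylbutanoate (C8 epimers) | CC[C@@H](C)C(=O)O[C@H]1CC[C@]2(C)CC(OOC(C)(C)C)C(=C(C)C)C[C@H]2[C@]1(C)OC(C)=O | intermediate
18 | (3S,4S,5R,10R)-4α-acetoxy-8-oxoeudesm-7(11)-en-3β-yl (R)-2-methylbutanoate | CC[C@@H](C)C(=O)O[C@H]1CC[C@]2(C)CC(=O)C(=C(C)C)C[C@H]2[C@]1(C)OC(C)=O | target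

**Totals**
Total step count: 9. Longest linear sequence: 9 steps, from (S)-carvone 1 to 18.

**Three steps most likely to fail**

Step 9 (the proposed new anodic oxidation; risk: attack at C6 or at the methyls, or peroxide formation at C11). The fallback uses known closed-shell chemistry in two stages and sets out from 16. Selenium dioxide (0.5 equiv) with t-BuOOH in CH2Cl2 performs an ene/[2,3]-sigmatropic allylic hydroxylation at the ring methylene, giving 4α-acetoxy-8-hydroxyeudesm-7(11)-en-3β-yl (R)-2-methylbutanoate F1. This allylic alcohol is then oxidized with Dess–Martin periodinane and the sequence comes back to the route at 18.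

Step 8 (risk: incomplete shift, over-migration into the ring, or partial reduction on the diester). The fallback moves the olefin transposition in front of the acylations and uses a closed-shell Rh–H insertion/β-hydride elimination instead of radical HAT. It sets out from diol 12, which is heated with RhCl3·3H2O (5 mol%) in EtOH at 75 °C to give eudesm-7(11)-ene-3β,4α-diol F2. Steglich esterification with 13 (DCC, DMAP) then gives 4α-hydroxyeudesm-7(11)-en-3β-yl (R)-2-methylbutanoate F3. Acetylation as in step 7 comes back to the route at 16.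

Step 7 (risk: the hindered tertiary 4α-OH acylates slowly or the C3 acyl group migrates). The fallback forms the C4–OAc bond by α-acetoxylation instead of by acylating the alcohol, and sets out from silyl enol ether 8. Pb(OAc)4 in CH2Cl2 at 0 °C delivers acetate from the α face to give 4α-acetoxy-7-epi-eudesm-11-en-3-one F4. Reduction with NaBH4/CeCl3 in MeOH at −78 °C, quenched cold with AcOH to suppress O4→O3 acetyl migration, gives 4α-acetoxy-7-epi-eudesm-11-en-3β-ol F5. Steglich esterification with 13 comes back to the route at 15.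

**Further compounds**
F1 | step 9 | 4α-acetoxy-8-hydroxyeudesm-7(11)-en-3β-yl (R)-2-methylbutanoate (C8 epimers) | CC[C@@H](C)C(=O)O[C@H]1CC[C@]2(C)CC(O)C(=C(C)C)C[C@H]2[C@]1(C)OC(C)=O
F2 | step 8 | eudesm-7(11)-ene-3β,4α-diol | O[C@H]1CC[C@]2(C)CCC(=C(C)C)C[C@H]2[C@]1(C)O
F3 | step 8 | 4α-hydroxyeudesm-7(11)-en-3β-yl (R)-2-methylbutanoate | CC[C@@H](C)C(=O)O[C@H]1CC[C@]2(C)CCC(=C(C)C)C[C@H]2[C@]1(C)O
F4 | step 7 | 4α-acetoxy-7-epi-eudesm-11-en-3-one | O=C1CC[C@]2(C)CC[C@H](C(C)=C)C[C@H]2[C@]1(C)OC(C)=O
F5 | step 7 | 4α-acetoxy-7-epi-eudesm-11-en-3β-ol | O[C@H]1CC[C@]2(C)CC[C@H](C(C)=C)C[C@H]2[C@]1(C)OC(C)=O
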